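Pterocarpan numbering is used throughout: ring A = C1–C4, C4a, C11b; ring B = O5, C6, C6a, C11a; ring C = O11; ring D = C6b, C7–C10, C10a. Compound numbers are those of the steps below.

## The problem

Lespecyrtin E4 (27) is a pterocarpan: a chroman (ring B) and a dihydrobenzofuran (ring C) share the C6a–C11a bond and are cis-fused. Each outer benzene ring carries a 2,2-dimethyl-2H-pyran. On ring A the pyran is linear (C2–C3, oxygen on C3). Ring D has no free position: pyran at C7–C8 (oxygen on C8), hydroxyl at C9, prenyl at C10, O11 at C10a. The only stereocentres are the adjacent C6a and C11a (both R). Once the rings exist either centre dictates the other through the cis fusion, but in an open-chain precursor they must be set together and absolutely. C11a is a benzylic ether para to the C3 oxygen and ionises easily. Acid also endangers the two chromene double bonds and would cyclise the C10 prenyl group onto the C9 phenol, and the three alkenes exclude hydrogenolysis. A pyran annulated late onto a 3-oxygenated ring A could go to C2 or C4, whereas on ring D every competing site can be blocked. The feature that opens the plan is that rings B and C are both aryl alkyl ethers (O5–C4a and O11–C10a) whose oxygens sit on the chain C6–C6a–C11a. Removing the two aryl–oxygen bonds leaves a 1,2-diarylpropane-1,3-diol, in which the anti (aldol sense) arrangement of the ring D aryl group and the C11a hydroxyl corresponds to the cis fusion.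

## Retrosynthesis

**C10–prenyl bond.** The last bond made joins C10 to the prenyl CH2. Direct C-prenylation of phenol 24 competes with O-alkylation, and acid-mediated variants are excluded by the chromenes. Cutting through an O-to-C shift leads to the 1,1-dimethylallyl ether 26. Its [3,3] rearrangement can only end at C10, because C8 and the para carbon C6b are substituted. Ether 26 comes from propargyl ether 25 by semi-hydrogenation, and 25 from 24 and chloride 9. The forward steps must be neutral and stay below the temperature at which an ortho-prenyl phenol cyclises.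

**O9–CH3 bond.** Phenol 24 is the demethylation product of 23. The methyl group is what keeps O9 distinct from O8. A silyl group on O9 would migrate once the neighbouring O8 phenoxide is formed, and acetal or benzyl groups would call for acid or hydrogen at the end. The precursor differs only by CH2. The forward reaction must be nucleophilic, not Lewis acidic, and must spare the C6 methylene, C11a and the tertiary pyran ethers.

**Ring D pyran (C7–C4' and O8–C2').** Compound 23 opens to the 1,1-dimethylpropargyl ether 22, that is phenol 21 plus 9, and 21 to silyl ether 20. Annulating after the core is built keeps the arylacetic unit mono-ortho-substituted for the aldol. Regiochemistry is fixed because C9 carries the methoxy group and only C7 is open. One ring is removed, leaving a pterocarpan whose two ring D oxygens are told apart by silyl (O8, off first with fluoride) and methyl (O9).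

**O5–C4a and O11–C10a (key disconnection).** The usual cuts of a pterocarpan, O11–C11a (benzylic cation or SN2 at the stereocentre) or O5–C6, need free phenols on both rings and act at or next to a stereocentre. Cutting both aryl–oxygen bonds puts the oxygens on the chain and turns 20 into the acyclic diol 18, with the two arenes present only as halides. The stereocentres are spectators. The forward reaction is a twofold palladium C–O coupling in fixed order: the primary alkoxide with the ring A halide first (ring B, via 19), then the C11a alkoxide with the ring D halide. Hence iodide on ring A and bromide on ring D.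

**C6a–C11a bond.** Diol 18 is the reduction product of imide 17, the aldol adduct of 7 and aldehyde 15. This cut lies between the stereocentres and forms both at once. Cutting C6a–C6b (α-arylation) or C11a–C11b (aryl addition) would set them one at a time. The aldehyde is aromatic and non-enolisable, the substrate class for which the MgCl2-catalysed anti-aldol of N-acyl oxazolidinones was developed. The reaction must deliver anti and facial selectivity with an α-aryl imide and tolerate aryl iodide and bromide.

**Imide 7.** Cutting the N–acyl bond gives acid 4 and auxiliary 5. Acid 4 comes from 2 by silylation and 2 from commercial 3-hydroxy-4-methoxyphenylacetic acid 1 by bromination. The oxygen pattern of ring D is bought, and only the bromine para to the phenol must be introduced. The triisopropylsilyl group is chosen over smaller silyl groups because it must survive caesium alkoxides at 90 °C.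

**Aldehyde 15.** The C7–I bond is cut first, giving 11, then the pyran, giving ether 10 from 4-hydroxybenzaldehyde 8 and 9. Rearranging before iodine is present is deliberate: 8 is symmetric, so the linear-versus-angular question does not arise, whereas an ether already bearing iodine meta to oxygen would offer two unequal ortho carbons. The forward lithiation must choose C7 over C5 and C8.

## Roads not taken

Alternative 1: The cut is at C11a–C11b and C6a–C6b, and three components are joined in a conjunctive cross-coupling. A ring A aryllithium adds to an E-alkenyl boronic ester that supplies C6, C6a and C11a. Pd(OAc)2 with a ferrocenyl bisphosphine (MandyPhos type) and a ring D aryl triflate then triggers 1,2-migration of ring A to C11a and aryl transfer to C6a, giving boronate A1. This is the most convergent road: chirality comes from a catalyst, and ring D arrives with its prenyl group, so no late rearrangements are needed. In these respects it is better than the chosen plan. Its weak points lie in this particular target. β-Substituted alkenyl boronates, an ortho-alkoxy migrating aryl group and an electron-rich ortho-substituted triflate are each at the edge of the method. Anti addition across the E-alkene places boron so that stereoretentive oxidation gives the C11a epimer of the alcohol in 18, so ring C must close with inversion or through the benzylic cation. The two phenols must be released from acetal ethers with acid while the prenyl group is already next to an oxygenated ring. The chosen plan sets against this an auxiliary-controlled aldol of known sense and ring closures that do not touch C11a, at the cost of a stoichiometric auxiliary and seven post-cyclisation steps.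

Alternative 2: Ring D is not bought but made. A 4-alkenyl-4-hydroxycyclobutenone derived from a squarate opens on heating to a dienyl ketene, 6π-electrocyclisation forms C10a–C6b, and tautomerisation gives hydroquinone A2 (Moore rearrangement). Its merit is real: all five ring D substituents, the prenyl group included, are written into the four-membered ring, so regiochemistry is certain without blocking groups or Claisen steps. The chosen plan reaches the same certainty only through two thermal rearrangements and an ether cleavage. Against it, the stereocentres must already exist in the alkenyl nucleophile, a cis-3-alkenyl-4-silyloxychroman, so the stereochemical problem is moved, not solved. Ring C must then be closed at C11a by displacing the silyloxy group through the cation. A2 is an air-sensitive hydroquinone with two phenols to tell apart, and the C9 methyl ether must still be cleaved. The alkenyl metal must also add to the correct carbonyl of an unsymmetrical cyclobutenedione. The chosen plan is simpler in stereochemistry and starts from commercial arenes.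

Alternative 3: The cut is at C11a–C11b, from a flat benzofuran in which ring A is tethered through the O5–C6 ether. A confined chiral imidodiphosphorimidate acid protonates C6a, and the C11a oxocarbenium ion is attacked by the ring A carbon para to the silyloxy group, closing ring B and giving A3. This is the shortest and only fully catalytic asymmetric entry to the pterocarpan core, and on step count to the core it beats the chosen plan. Its weak points are as follows. Enantioselective protonation of a weakly basic benzofuran is not established, and reversible protonation would erode the C6a configuration. A3 carries neither pyran. The ring A pyran would have to be annulated by rearrangement of a 3-O-propargyl ether that can reach both C2 and C4, with the doubly oxygen-flanked C4 a serious competitor. The two silyl ethers on rings A and D must be told apart, and the C9 methyl ether remains. The chosen plan fixes the linear ring A pyran at the fragment stage, where the phenol is symmetric, and pays with a longer route to the core.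

Key step: step 9

Assumption: the magnesium-catalysed aldol of arylacetyl imide 7 is taken to follow the sense established for N-propionyl oxazolidinones (chelated Z-enolate attacked on the face away from the benzyl group, anti adduct), which is why the (R)-auxiliary 5 is used.

## Steps

Step 1
Reactants: 1 3-hydroxy-4-methoxyphenylacetic acid
Product: 2 2-bromo-5-hydroxy-4-methoxyphenylacetic acid
Conditions: NBS (1.0 equiv), MeCN, 0 °C
Reagents that add atoms: N-bromosuccinimide, O=C1CCC(=O)N1Br
Why: Electrophilic aromatic bromination directed by the free phenol; the position para to the hydroxyl is the only unhindered activated site, since the one open ortho carbon lies between the hydroxyl and the CH2CO2H group.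

Step 2
Reactants: 2 2-bromo-5-hydroxy-4-methoxyphenylacetic acid
Product: 4 2-[2-bromo-4-methoxy-5-(triisopropylsilyloxy)phenyl]acetic acid, via bis-silylated ester 3 (not isolated)
Conditions: iPr3SiCl (2.2 equiv), imidazole, DMF, 23 °C; then K2CO3, MeOH–H2O, 0 °C; 1 M HCl to pH 3
Reagents that add atoms: chlorotriisopropylsilane, CC(C)[Si](Cl)(C(C)C)C(C)C
Why: Imidazole-promoted silylation of phenol and acid followed by selective hydrolysis of the much more labile silyl ester; the hindered aryl silyl ether is kept because it must later withstand caesium alkoxides and can be removed with fluoride, without acid, next to the O9 methyl ether.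

Step 3
Reactants: 4 2-[2-bromo-4-methoxy-5-(triisopropylsilyloxy)phenyl]acetic acid; 5 (R)-4-benzyl-1,3-oxazolidin-2-one
Product: 7 (R)-4-benzyl-3-{2-[2-bromo-4-methoxy-5-(triisopropylsilyloxy)phenyl]acetyl}-1,3-oxazolidin-2-one, via mixed pivalic anhydride 6 (not isolated)
Conditions: Me3CCOCl, Et3N, THF, −20 °C; then 5, LiCl, −20 to 23 °C
Reagents that add atoms: none
Why: N-Acylation of the oxazolidinone through the mixed pivalic anhydride with LiCl/Et3N activation (standard one-flask imide formation); the hindered pivaloyl carbonyl directs attack to the arylacetyl carbonyl.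

Step 4
Reactants: 8 4-hydroxybenzaldehyde; 9 3-chloro-3-methylbut-1-yne
Product: 10 4-(2-methylbut-3-yn-2-yloxy)benzaldehyde
Conditions: DBU, CuCl2 (1 mol %), MeCN, 0 to 23 °C
Reagents that add atoms: none
Why: Copper-catalysed O-alkylation of a phenol with a tertiary propargylic chloride, the standard entry to aryl 1,1-dimethylpropargyl ethers, which works well for electron-poor phenols.

Step 5
Reactants: 10 4-(2-methylbut-3-yn-2-yloxy)benzaldehyde
Product: 11 2,2-dimethyl-2H-chromene-6-carbaldehyde
Conditions: N,N-diethylaniline, 190 °C
Reagents that add atoms: none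
Why: Aromatic propargyl Claisen rearrangement, 1,5-hydrogen shift and oxa-6π electrocyclisation give the 2,2-dimethylchromene; the two ortho carbons of 10 are equivalent, so only one chromene can form.

Step 6
Reactants: 11 2,2-dimethyl-2H-chromene-6-carbaldehyde
Product: 15 7-iodo-2,2-dimethyl-2H-chromene-6-carbaldehyde, via lithium amino alkoxide 12 (not isolated), via C7-lithiated amino alkoxide 13 (not isolated), via C7-iodo amino alkoxide 14 (not isolated)
Conditions: LiN(Me)CH2CH2NMe2 (from the amine and n-BuLi), THF, −20 °C; n-BuLi (3 equiv), −20 °C; I2, −78 to 23 °C; aq. NH4Cl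
Reagents that add atoms: iodine, [I][I]
Why: α-Amino alkoxide-directed ortho-lithiation: the aldehyde is masked in the flask as the chelating alkoxide 12, which directs n-BuLi to its ortho position; C5 is blocked between the alkoxide carbon and the ring fusion, so lithiation should occur at C7 (13), iodine gives 14 and aqueous work-up releases the aldehyde; the diamine-derived alkoxide is a stronger director than the para ring oxygen, which would point to C8.

Step 7
Reactants: 7 (R)-4-benzyl-3-{2-[2-bromo-4-methoxy-5-(triisopropylsilyloxy)phenyl]acetyl}-1,3-oxazolidin-2-one; 15 7-iodo-2,2-dimethyl-2H-chromene-6-carbaldehyde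
Product: 17 (R)-4-benzyl-3-{(2S,3R)-2-[2-bromo-4-methoxy-5-(triisopropylsilyloxy)phenyl]-3-hydroxy-3-(7-iodo-2,2-dimethyl-2H-chromen-6-yl)propanoyl}-1,3-oxazolidin-2-one, via trimethylsilyl ether 16 (not isolated)
Conditions: MgCl2 (0.2 equiv), Et3N, Me3SiCl, EtOAc, 23 °C; then CF3CO2H (cat.), MeOH
Reagents that add atoms: none
Why: Magnesium halide-catalysed anti-aldol reaction of an N-acyl oxazolidinone with a non-enolisable aromatic aldehyde: soft enolisation gives the chelated Z-enolate, the aldehyde adds to the face away from the benzyl group (C6a, 2S) through the anti-selective transition state (C11a, 3R), silylation of the aldolate to 16 makes the step irreversible, and methanolysis frees 17.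

Step 8
Reactants: 17 the (2S,3R) aldol adduct
Product: 18 (1R,2R)-2-[2-bromo-4-methoxy-5-(triisopropylsilyloxy)phenyl]-1-(7-iodo-2,2-dimethyl-2H-chromen-6-yl)propane-1,3-diol
Conditions: LiBH4, MeOH (1 equiv), THF, 0 °C
Reagents that add atoms: none
Why: Reductive cleavage of the N-acyl oxazolidinone with LiBH4 gives the primary alcohol and returns auxiliary 5; aryl halides, silyl ether and chromene are inert and neither stereocentre is touched.

Step 9
Reactants: 18 (1R,2R)-2-[2-bromo-4-methoxy-5-(triisopropylsilyloxy)phenyl]-1-(7-iodo-2,2-dimethyl-2H-chromen-6-yl)propane-1,3-diol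
Product: 20 (6aR,11aR)-9-methoxy-8-(triisopropylsilyloxy)pterocarpan bearing a 2,2-dimethyl-2H-pyran ring fused at C2–C3 (oxygen on C3), via bromo chromanol 19 (not isolated)
Conditions: Pd2(dba)3 (3 mol %), 2-(di-tert-butylphosphino)-1,1'-binaphthyl (7 mol %), Cs2CO3 (3 equiv), toluene, 50 °C, then 90 °C
Reagents that add atoms: none
Why: Zerovalent palladium carrying the bulky di-tert-butylbiarylphosphine inserts first into the C4a–I bond at 50 °C, because an aryl iodide adds much faster than the electron-rich, ortho-branched aryl bromide para to the silyloxy group. Of the two caesium alkoxides only the primary C6 alkoxide can reach this palladium centre productively (seven-membered oxapalladacycle, whereas the C11a alkoxide could only give a four-membered ring), so aryl–oxygen reductive elimination closes the six-membered ring B and gives 19. Raising the temperature to 90 °C brings in the C10a–Br bond; the only hydroxyl left is at C11a, which forms a six-membered oxapalladacycle and eliminates to the five-membered ring C. The closest known reaction type is the palladium-catalysed intramolecular etherification of aryl bromides and chlorides with primary and secondary alcohols to chromans and dihydrobenzofurans under di-tert-butylphosphinobiaryl/Cs2CO3 conditions, which leaves carbinol stereocentres intact. No stereocentre is created: C6a and C11a come from 18, and because both new bonds are made at aromatic carbons the C11a–O and C6–O bonds are never broken, so the anti relationship of 18 becomes the cis ring fusion. The step needs chemoselectivity between ring B closure and the competing five-membered closure of the primary alkoxide onto the ring D bromide; this is secured by the iodide-before-bromide order of oxidative addition, reinforced by the temperature programme, so that no primary hydroxyl remains when the bromide reacts. The bulky electron-rich ligand is also what lets C–O reductive elimination outrun β-hydride elimination of the secondary benzylic alkoxide.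

Step 10
Reactants: 20 the 8-silyloxy-9-methoxy pterocarpan
Product: 21 (6aR,11aR)-8-hydroxy-9-methoxypterocarpan bearing the 2,2-dimethyl-2H-pyran ring at C2–C3 (oxygen on C3)
Conditions: Bu4NF, AcOH, THF, 0 °C
Reagents that add atoms: none
Why: Fluoride cleaves the aryl silyl ether (strong Si–F bond) while acetic acid buffers the phenoxide; ethers, chromene and the benzylic C11a–O bond are inert to fluoride.

Step 11
Reactants: 21 the 8-hydroxy-9-methoxy pterocarpan; 9 3-chloro-3-methylbut-1-yne
Product: 22 (6aR,11aR)-9-methoxy-8-(2-methylbut-3-yn-2-yloxy)pterocarpan bearing the 2,2-dimethyl-2H-pyran ring at C2–C3 (oxygen on C3)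
Conditions: DBU, CuCl2 (1 mol %), MeCN, 0 °C
Reagents that add atoms: none
Why: The same copper-catalysed propargylation as in step 4; the O8 phenol is the only acidic site.

Step 12
Reactants: 22 the 8-O-propargyl ether
Product: 23 (6aR,11aR)-9-methoxypterocarpan bearing 2,2-dimethyl-2H-pyran rings at C2–C3 (oxygen on C3) and C7–C8 (oxygen on C8)
Conditions: o-xylene, 140 °C
Reagents that add atoms: none
Why: Propargyl Claisen rearrangement, 1,5-hydrogen shift and oxa-6π electrocyclisation as in step 5; C9 carries the methoxy group, so the sequence can only end productively at C7, which fixes the position of the second pyran, and the electron-rich ether rearranges at a lower temperature than 10.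

Step 13
Reactants: 23 the 9-methoxy bis-pyrano pterocarpan
Product: 24 (6aR,11aR)-9-hydroxypterocarpan bearing 2,2-dimethyl-2H-pyran rings at C2–C3 (oxygen on C3) and C7–C8 (oxygen on C8)
Conditions: NaSEt (5 equiv), DMF, 120 °C; then 1 M HCl to pH 6, 0 °C
Reagents that add atoms: none
Why: SN2 demethylation of the aryl methyl ether by ethanethiolate; a methyl carbon reacts far faster than the β-branched C6 methylene, the secondary benzylic C11a or the tertiary pyran carbons, and no acid is involved, so chromenes and core should survive, as in thiolate demethylations of methoxy-2,2-dimethylchromenes.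

Step 14
Reactants: 24 the 9-hydroxy bis-pyrano pterocarpan; 9 3-chloro-3-methylbut-1-yne
Product: 25 (6aR,11aR)-9-(2-methylbut-3-yn-2-yloxy)pterocarpan bearing the two 2,2-dimethyl-2H-pyran rings
Conditions: DBU, CuCl2 (1 mol %), MeCN, 0 °C
Reagents that add atoms: none
Why: Copper-catalysed propargylation of the single phenol as in steps 4 and 11; the ether is kept cold so that it cannot cyclise to a third pyran.

Step 15
Reactants: 25 the 9-O-propargyl ether
Product: 26 (6aR,11aR)-9-(2-methylbut-3-en-2-yloxy)pterocarpan bearing the two 2,2-dimethyl-2H-pyran rings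
Conditions: H2 (1 atm), Pd/CaCO3 poisoned with Pb(OAc)2 (Lindlar catalyst), quinoline, EtOAc, 23 °C
Reagents that add atoms: none
Why: Lindlar semi-hydrogenation of the terminal alkyne to the 1,1-dimethylallyl ether; the poisoned catalyst does not reduce the disubstituted chromene double bonds or cleave the benzylic ether, and uptake is stopped at one equivalent.

Step 16
Reactants: 26 the 9-O-(1,1-dimethylallyl) ether
Product: 27 lespecyrtin E4
Conditions: o-xylene, 130 °C
Reagents that add atoms: none
Why: Aromatic Claisen rearrangement of a tertiary allyl aryl ether: the [3,3] shift goes to C10, the only free ortho carbon (C8 and the para carbon C6b are substituted), allyl inversion turns the 1,1-dimethylallyl group into the prenyl group and tautomerisation restores the C9 phenol; neutral conditions protect the prenyl phenol and the chromenes.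

## Compound list

1 | 3-hydroxy-4-methoxyphenylacetic acid | COc1ccc(CC(=O)O)cc1O | starting material
2 | 2-bromo-5-hydroxy-4-methoxyphenylacetic acid | COc1cc(Br)c(CC(=O)O)cc1O | intermediate
3 | triisopropylsilyl 2-[2-bromo-4-methoxy-5-(triisopropylsilyloxy)phenyl]acetate | COc1cc(Br)c(CC(=O)O[Si](C(C)C)(C(C)C)C(C)C)cc1O[Si](C(C)C)(C(C)C)C(C)C | intermediate
4 | 2-[2-bromo-4-methoxy-5-(triisopropylsilyloxy)phenyl]acetic acid | COc1cc(Br)c(CC(=O)O)cc1O[Si](C(C)C)(C(C)C)C(C)C | intermediate
5 | (R)-4-benzyl-1,3-oxazolidin-2-one | O=C1N[C@H](Cc2ccccc2)CO1 | starting material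
6 | mixed anhydride of 4 with pivalic acid | COc1cc(Br)c(CC(=O)OC(=O)C(C)(C)C)cc1O[Si](C(C)C)(C(C)C)C(C)C | intermediate
7 | (R)-4-benzyl-3-{2-[2-bromo-4-methoxy-5-(triisopropylsilyloxy)phenyl]acetyl}-1,3-oxazolidin-2-one | COc1cc(Br)c(CC(=O)N2[C@H](Cc3ccccc3)COC2=O)cc1O[Si](C(C)C)(C(C)C)C(C)C | intermediate
8 | 4-hydroxybenzaldehyde | O=Cc1ccc(O)cc1 | starting material
9 | 3-chloro-3-methylbut-1-yne | C#CC(C)(C)Cl | starting material
10 | 4-(2-methylbut-3-yn-2-yloxy)benzaldehyde | O=Cc1ccc(OC(C)(C)C#C)cc1 | intermediate
11 | 2,2-dimethyl-2H-chromene-6-carbaldehyde | O=Cc1ccc2OC(C)(C)C=Cc2c1 | intermediate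
12 | lithium α-amino alkoxide from 11 and lithium N,N,N'-trimethylethylenediamide | [Li]OC(N(C)CCN(C)C)c1ccc2OC(C)(C)C=Cc2c1 | intermediate
13 | C7-lithiated derivative of 12 | [Li]OC(N(C)CCN(C)C)c1cc2C=CC(C)(C)Oc2cc1[Li] | intermediate
14 | C7-iodinated lithium α-amino alkoxide | [Li]OC(N(C)CCN(C)C)c1cc2C=CC(C)(C)Oc2cc1I | intermediate
15 | 7-iodo-2,2-dimethyl-2H-chromene-6-carbaldehyde | O=Cc1cc2C=CC(C)(C)Oc2cc1I | intermediate
16 | O-trimethylsilyl ether of aldol adduct 17 | O=C(N1[C@H](Cc2ccccc2)COC1=O)[C@@H](c1cc(O[Si](C(C)C)(C(C)C)C(C)C)c(OC)cc1Br)[C@@H](O[Si](C)(C)C)c1cc2C=CC(C)(C)Oc2cc1I | intermediate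
17 | (R)-4-benzyl-3-{(2S,3R)-2-[2-bromo-4-methoxy-5-(triisopropylsilyloxy)phenyl]-3-hydroxy-3-(7-iodo-2,2-dimethyl-2H-chromen-6-yl)propanoyl}-1,3-oxazolidin-2-one | O=C(N1[C@H](Cc2ccccc2)COC1=O)[C@@H](c1cc(O[Si](C(C)C)(C(C)C)C(C)C)c(OC)cc1Br)[C@@H](O)c1cc2C=CC(C)(C)Oc2cc1I | intermediate
18 | (1R,2R)-2-[2-bromo-4-methoxy-5-(triisopropylsilyloxy)phenyl]-1-(7-iodo-2,2-dimethyl-2H-chromen-6-yl)propane-1,3-diol | OC[C@@H](c1cc(O[Si](C(C)C)(C(C)C)C(C)C)c(OC)cc1Br)[C@@H](O)c1cc2C=CC(C)(C)Oc2cc1I | intermediate
19 | (3R,4R)-3-[2-bromo-4-methoxy-5-(triisopropylsilyloxy)phenyl]-8,8-dimethyl-3,4-dihydro-2H,8H-pyrano[3,2-g]chromen-4-ol (cis) | O1C[C@@H](c2cc(O[Si](C(C)C)(C(C)C)C(C)C)c(OC)cc2Br)[C@@H](O)c2cc3C=CC(C)(C)Oc3cc21 | intermediate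
20 | (6aR,11aR)-9-methoxy-8-(triisopropylsilyloxy)pterocarpan with a 2,2-dimethyl-2H-pyran fused at C2–C3 (oxygen on C3) | COc1cc2O[C@H]3c4cc5C=CC(C)(C)Oc5cc4OC[C@H]3c2cc1O[Si](C(C)C)(C(C)C)C(C)C | intermediate
21 | (6aR,11aR)-8-hydroxy-9-methoxypterocarpan with the C2–C3 pyran | COc1cc2O[C@H]3c4cc5C=CC(C)(C)Oc5cc4OC[C@H]3c2cc1O | intermediate
22 | (6aR,11aR)-9-methoxy-8-(2-methylbut-3-yn-2-yloxy)pterocarpan with the C2–C3 pyran | COc1cc2O[C@H]3c4cc5C=CC(C)(C)Oc5cc4OC[C@H]3c2cc1OC(C)(C)C#C | intermediate
23 | (6aR,11aR)-9-methoxypterocarpan with 2,2-dimethyl-2H-pyrans at C2–C3 (oxygen on C3) and C7–C8 (oxygen on C8) | COc1cc2O[C@H]3c4cc5C=CC(C)(C)Oc5cc4OC[C@H]3c2c6C=CC(C)(C)Oc16 | intermediate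
24 | (6aR,11aR)-9-hydroxypterocarpan with the two pyrans (10-desprenyl lespecyrtin E4) | Oc1cc2O[C@H]3c4cc5C=CC(C)(C)Oc5cc4OC[C@H]3c2c6C=CC(C)(C)Oc16 | intermediate
25 | 9-O-(2-methylbut-3-yn-2-yl) ether of 24 | C#CC(C)(C)Oc1cc2O[C@H]3c4cc5C=CC(C)(C)Oc5cc4OC[C@H]3c2c6C=CC(C)(C)Oc16 | intermediate
26 | 9-O-(2-methylbut-3-en-2-yl) ether of 24 | C=CC(C)(C)Oc1cc2O[C@H]3c4cc5C=CC(C)(C)Oc5cc4OC[C@H]3c2c6C=CC(C)(C)Oc16 | intermediate
27 | lespecyrtin E4, (6aR,11aR) | CC(C)=CCc1c(O)c2c(c3c1O[C@H]1c4cc5c(cc4OC[C@@H]31)OC(C)(C)C=C5)C=CC(C)(C)O2 | target

## Step count and risk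

Total: 16 steps. Longest linear sequence: 13 steps (steps 1–3 and 7–16; the ring A branch, steps 4–6 and 7–16, is equally long).

**Step 9 (key step).** The most likely failure is loss of the programmed order. If the bromide undergoes oxidative addition while the primary hydroxyl is still free, the primary alkoxide closes a five-membered ring onto ring D and the material is lost. The second risk is β-hydride elimination of the secondary benzylic alkoxide on palladium, which oxidises C11a and reduces the carbon–halogen bond. Fallback: split the operation and change the metal for the first closure. From 18, CuI with 3,4,7,8-tetramethyl-1,10-phenanthroline and Cs2CO3 in toluene (Ullmann-type coupling of aliphatic alcohols, which takes aryl iodides and leaves aryl bromides) closes ring B only and gives 19, now isolated. Compound 19 is then cyclised to 20 with the palladium system of step 9. If β-hydride elimination persists, the same copper system at higher temperature is used, since copper alkoxides do not open that pathway. The fallback returns to the route at 20.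

**Step 7.** The arylacetyl imide enolises easily and the adduct keeps an acidic α-hydrogen. The likely failures are therefore erosion of the anti and facial selectivity, epimerisation at C6a, and retro-aldol cleavage on desilylation. Fallback: change the auxiliary class and with it the organisation of the enolate. From 4, coupling with (S)-4-benzyl-1,3-thiazolidine-2-thione F1 (EDC, DMAP) gives (S)-4-benzyl-3-{2-[2-bromo-4-methoxy-5-(triisopropylsilyloxy)phenyl]acetyl}-1,3-thiazolidine-2-thione F2. Its aldol with 15 under MgBr2·OEt2 (10 mol %), Et3N and Me3SiCl in EtOAc, followed by acidic work-up, gives the anti adduct (S)-4-benzyl-3-{(2S,3R)-2-[2-bromo-4-methoxy-5-(triisopropylsilyloxy)phenyl]-3-hydroxy-3-(7-iodo-2,2-dimethyl-2H-chromen-6-yl)propanoyl}-1,3-thiazolidine-2-thione F3. This series is expected to react through the enolate face opposite to that of the oxazolidinone series, hence the (S)-auxiliary. NaBH4 in wet THF removes the thione auxiliary and the route is rejoined at 18, where the configuration is checked against material from step 8.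

**Step 6.** Lithiation may be incomplete or go to C8 next to the ring oxygen, and butyllithium may add to the chromene double bond or to the aldehyde if the alkoxide is not fully formed. Fallback: bring the iodine in with the starting material. 4-Hydroxy-2-iodobenzaldehyde F4 is propargylated with 9 (DBU, CuCl2) to 2-iodo-4-(2-methylbut-3-yn-2-yloxy)benzaldehyde F5, and heating as in step 5 gives 15. It must be separated from the isomer formed by rearrangement to the carbon next to iodine. This is one step shorter but not regiocontrolled, which is why it is the reserve. It sets out from 9 and returns at 15.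

**Step 13.** Cleavage of the electron-rich, flanked methyl ether may be slow. Under forcing conditions thiolate could begin to open ring B at C6 or degrade the bis-chromene. Fallback: move both the ring D annulation and the methyl cleavage to the fragment stage, so that O9 is a silyl ether from then on.
- From 2, Fischer esterification (MeOH, H2SO4) gives methyl 2-(2-bromo-5-hydroxy-4-methoxyphenyl)acetate F6.
- Propargylation with 9 gives methyl 2-[2-bromo-4-methoxy-5-(2-methylbut-3-yn-2-yloxy)phenyl]acetate F7.
- Heating gives methyl 2-(6-bromo-8-methoxy-2,2-dimethyl-2H-chromen-5-yl)acetate F8, since only one ortho carbon is free.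
- NaSEt in DMF cleaves the aryl methyl ether and the methyl ester of this robust bicycle to 2-(6-bromo-8-hydroxy-2,2-dimethyl-2H-chromen-5-yl)acetic acid F9.
- Silylation as in step 2 gives 2-[6-bromo-2,2-dimethyl-8-(triisopropylsilyloxy)-2H-chromen-5-yl]acetic acid F10.
- Acylation of 5 as in step 3 gives (R)-4-benzyl-3-{2-[6-bromo-2,2-dimethyl-8-(triisopropylsilyloxy)-2H-chromen-5-yl]acetyl}-1,3-oxazolidin-2-one F11.
- The aldol with 15 as in step 7 gives the (2S,3R) adduct (R)-4-benzyl-3-{(2S,3R)-2-[6-bromo-2,2-dimethyl-8-(triisopropylsilyloxy)-2H-chromen-5-yl]-3-hydroxy-3-(7-iodo-2,2-dimethyl-2H-chromen-6-yl)propanoyl}-1,3-oxazolidin-2-one F12.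
- LiBH4 gives (1R,2R)-2-[6-bromo-2,2-dimethyl-8-(triisopropylsilyloxy)-2H-chromen-5-yl]-1-(7-iodo-2,2-dimethyl-2H-chromen-6-yl)propane-1,3-diol F13.
- The double C–O coupling of step 9 gives the (6aR,11aR)-9-(triisopropylsilyloxy)pterocarpan with both pyrans F14, which Bu4NF converts into 24.

The price is an aldol with an arylacetyl imide substituted at both ortho positions.

**Step 16.** The tertiary allyl ether may fragment (loss of isoprene, returning 24) instead of rearranging, or the product may cyclise through its phenol and prenyl group if heating is prolonged. Fallback: direct ortho C-prenylation. The sodium phenoxide of 24 (NaH, toluene, no polar cosolvent) is alkylated with 1-bromo-3-methylbut-2-ene. C-Alkylation of phenoxides in non-polar media goes to the ortho carbon, here only C10, and gives 27 directly from 24. The O-prenyl ether by-product is separated.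

## Further compounds

F0 | step 9 | none | none
F1 | step 7 | (S)-4-benzyl-1,3-thiazolidine-2-thione | S=C1N[C@@H](Cc2ccccc2)CS1
F2 | step 7 | (S)-4-benzyl-3-{2-[2-bromo-4-methoxy-5-(triisopropylsilyloxy)phenyl]acetyl}-1,3-thiazolidine-2-thione | COc1cc(Br)c(CC(=O)N2[C@@H](Cc3ccccc3)CSC2=S)cc1O[Si](C(C)C)(C(C)C)C(C)C
F3 | step 7 | (S)-4-benzyl-3-{(2S,3R)-2-[2-bromo-4-methoxy-5-(triisopropylsilyloxy)phenyl]-3-hydroxy-3-(7-iodo-2,2-dimethyl-2H-chromen-6-yl)propanoyl}-1,3-thiazolidine-2-thione | O=C(N1[C@@H](Cc2ccccc2)CSC1=S)[C@@H](c1cc(O[Si](C(C)C)(C(C)C)C(C)C)c(OC)cc1Br)[C@@H](O)c1cc2C=CC(C)(C)Oc2cc1I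
F4 | step 6 | 4-hydroxy-2-iodobenzaldehyde | O=Cc1ccc(O)cc1I
F5 | step 6 | 2-iodo-4-(2-methylbut-3-yn-2-yloxy)benzaldehyde | O=Cc1ccc(OC(C)(C)C#C)cc1I
F6 | step 13 | methyl 2-(2-bromo-5-hydroxy-4-methoxyphenyl)acetate | COC(=O)Cc1cc(O)c(OC)cc1Br
F7 | step 13 | methyl 2-[2-bromo-4-methoxy-5-(2-methylbut-3-yn-2-yloxy)phenyl]acetate | COC(=O)Cc1cc(OC(C)(C)C#C)c(OC)cc1Br
F8 | step 13 | methyl 2-(6-bromo-8-methoxy-2,2-dimethyl-2H-chromen-5-yl)acetate | COC(=O)Cc1c(Br)cc(OC)c2OC(C)(C)C=Cc12
F9 | step 13 | 2-(6-bromo-8-hydroxy-2,2-dimethyl-2H-chromen-5-yl)acetic acid | OC(=O)Cc1c(Br)cc(O)c2OC(C)(C)C=Cc12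
F10 | step 13 | 2-[6-bromo-2,2-dimethyl-8-(triisopropylsilyloxy)-2H-chromen-5-yl]acetic acid | OC(=O)Cc1c(Br)cc(O[Si](C(C)C)(C(C)C)C(C)C)c2OC(C)(C)C=Cc12
F11 | step 13 | (R)-4-benzyl-3-{2-[6-bromo-2,2-dimethyl-8-(triisopropylsilyloxy)-2H-chromen-5-yl]acetyl}-1,3-oxazolidin-2-one | O=C(Cc1c(Br)cc(O[Si](C(C)C)(C(C)C)C(C)C)c2OC(C)(C)C=Cc12)N1[C@H](Cc2ccccc2)COC1=O
F12 | step 13 | (R)-4-benzyl-3-{(2S,3R)-2-[6-bromo-2,2-dimethyl-8-(triisopropylsilyloxy)-2H-chromen-5-yl]-3-hydroxy-3-(7-iodo-2,2-dimethyl-2H-chromen-6-yl)propanoyl}-1,3-oxazolidin-2-one | O=C(N1[C@H](Cc2ccccc2)COC1=O)[C@@H](c1c(Br)cc(O[Si](C(C)C)(C(C)C)C(C)C)c2OC(C)(C)C=Cc12)[C@@H](O)c1cc2C=CC(C)(C)Oc2cc1I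
F13 | step 13 | (1R,2R)-2-[6-bromo-2,2-dimethyl-8-(triisopropylsilyloxy)-2H-chromen-5-yl]-1-(7-iodo-2,2-dimethyl-2H-chromen-6-yl)propane-1,3-diol | OC[C@@H](c1c(Br)cc(O[Si](C(C)C)(C(C)C)C(C)C)c2OC(C)(C)C=Cc12)[C@@H](O)c1cc2C=CC(C)(C)Oc2cc1I
F14 | step 13 | (6aR,11aR)-9-(triisopropylsilyloxy)pterocarpan with 2,2-dimethyl-2H-pyrans at C2–C3 (oxygen on C3) and C7–C8 (oxygen on C8) | CC(C)[Si](C(C)C)(C(C)C)Oc1cc2O[C@H]3c4cc5C=CC(C)(C)Oc5cc4OC[C@H]3c2c6C=CC(C)(C)Oc16
F0 | step 16 | none | none
A1 | alternative 1 | pinacol ester of 3-(tert-butyldimethylsilyloxy)-2-[5-(tert-butyldimethylsilyloxy)-4-methoxy-2-(methoxymethoxy)-3-(3-methylbut-2-enyl)phenyl]-1-[2,2-dimethyl-7-(2-trimethylsilylethoxymethoxy)-2H-chromen-6-yl]propylboronic acid, configuration as in the SMILES | CC(C)(C)[Si](C)(C)OC[C@@H](c1cc(O[Si](C)(C)C(C)(C)C)c(OC)c(CC=C(C)C)c1OCOC)[C@H](B2OC(C)(C)C(C)(C)O2)c1cc2C=CC(C)(C)Oc2cc1OCOCC[Si](C)(C)C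
A2 | alternative 2 | cis-4-(tert-butyldimethylsilyloxy)-3-[2,5-dihydroxy-4-methoxy-3-(3-methylbut-2-enyl)phenyl]-8,8-dimethyl-3,4-dihydro-2H,8H-pyrano[3,2-g]chromene | CC(C)=CCc1c(O)c(cc(O)c1OC)[C@@H]2COc3cc4OC(C)(C)C=Cc4cc3[C@@H]2O[Si](C)(C)C(C)(C)C
A3 | alternative 3 | (6aR,11aR)-3,8-bis(tert-butyldimethylsilyloxy)-9-methoxypterocarpan | COc1cc2O[C@H]3c4ccc(O[Si](C)(C)C(C)(C)C)cc4OC[C@H]3c2cc1O[Si](C)(C)C(C)(C)C
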